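## Analysis of the target

Compound 21 is a monocyclic acid: one cyclohex-3-ene ring that carries a 7-coumarinyl ether, with no ring fusion to lean on. The ring is numbered C1 (quaternary; CH3 and CH2CH2CO2H), C2 (H and CH2OAr, carbon C7), C3(CH3)=C4, C5 (H and isopropenyl: central carbon C8, =CH2 carbon C9) and C6 (CH2). The configuration is (1R,2R,5S): the propanoic chain on C1, C7 on C2 and the isopropenyl group on C5 lie on one face, and the C1 methyl on the other. C1 is an all-carbon quaternary centre whose two arms (CH3, CH2CH2CO2H) differ little in size, and C2 and C5 are 1,4-related across C3=C4, so neither can steer the other by ordinary substrate control. The coumarin lactone opens in base (reversibly), both alkenes rule out hydrogenation and strong acid, and C2 epimerises and C3=C4 drifts into conjugation whenever C7 is an aldehyde. The strategy rests on one observation: C2 and C5 flank C3=C4 like the bridgeheads of a bicyclo[2.2.2]oct-2-ene. A temporary C7–C8 bond turns C2–C3=C4–C5–C8–C7 into a Diels–Alder cyclohexene. Because C7 bears oxygen and C8 bears C9, that bond can later be cut by a Grob fragmentation that returns C7 as CHO and C8=C9 as the isopropenyl alkene.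

## Retrosynthetic reasoning

**21 to 18 and 19.** The aryl ether C7–O bond and the methyl ester are removed first, 21 coming from ester 20. The coumarin is the most base-sensitive part and the phenol 19 is a good Mitsunobu partner, so it is attached last to the primary alcohol of 18. No stereocentre is touched.

**18 to 15.** C7 and C8 are reconnected (retro-Grob), C9 is given a sulfonate and the C7 oxygen is tied to the chain carboxyl as a lactone. This converts the 1,4-cis relationship of C2 and C5 into the trivial fact that both are bridgeheads of one bicycle. Forward, alcoholysis of lactone 15 must free alkoxide 16, which fragments to aldehyde 17, and a hydride donor present in the flask must reduce 17 to 18 before C2 can epimerise.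

**15 to 13.** Only functional-group changes at C9: mesylate 15 from alcohol 14, and 14 from aldehyde 13. The aldehyde level at C9 is wanted one step earlier because it activates the dienophile.

**13 to 12.** The C2–C7 and C5–C8 bonds are cut together (retro-Diels–Alder). They are cut here because the lactone already ties C7 to C1. In precursor 12 the dienophile therefore hangs from the quaternary carbon and can reach only the diene face that carries the chain. One centre, C1, then dictates C2 and C5. Forward, the enal of 12 must add across C2 and C5 faster than the diene isomerises.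

**12 to 8 and 10.** The enol ester C(=O)–O bond is cut. Acid 8 is activated as chloride 11 and O-acylates the formyl enolate 10, which comes from the vinylogous formamide 9 by hydrolysis. This puts the whole dienophile on in one step.

**8 to 4.** Acid 8 comes from ester 7. Its diene C2=C3–C4=C5 is traced to the enone C4(=O)–C3=C2 of 4: dienolate 5, dienyl triflate 6, then replacement of OTf by H. Since C1 is quaternary, the enone can enolise only towards C5, so the diene position is unambiguous.

**4 to 1 and 2.** The C1–C6 bond (Michael addition) and the C2=C3 bond (aldol condensation) are cut, through keto aldehyde 3. Aldehyde 1 supplies C1 with its methyl and chain, and C2. Enone 2 supplies C3 with its methyl, C4, C5 and C6. The forward reaction has to set the single stereocentre C1 by amine catalysis; the racemic stereocentre of 1 is erased in the enamine.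

## Alternatives that were turned down

**Alternative 1:** Disconnection of C1–CH3 and C2–C7 on enone A2, (5S)-3-[2-(1,3-dioxolan-2-yl)ethyl]-5-(prop-1-en-2-yl)cyclohex-2-en-1-one.
- **Key step:** Me2CuLi delivers methyl to C1 and the resulting enolate is trapped at C2 by CH2O, giving hydroxymethyl ketone A1.
- **For:** both new centres form in the right sense by well-understood rules (methyl trans to the C5 group, electrophile trans to the new methyl). Every reaction type is known and the chain is already in place.
- **Against:** C5 must exist beforehand, and A2 is not a chiral-pool compound, so a separate asymmetric operation is needed. Cuprate addition to a β,β-disubstituted enone is slow, and the hindered enolate reacts poorly with monomeric CH2O. A1 is a β-hydroxy ketone open to retro-aldol, dehydration and epimerisation at C2. The C3 ketone must still become C3(CH3)=C4 and the acetal the acid.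
- **Comparison:** on precedent Alternative 1 is stronger, since the chosen key step is untested. The chosen route instead draws all three stereocentres from one catalytically made centre, makes the C2/C5 cis relationship a geometric necessity, and never places C2 next to a ketone.

**Alternative 2:** Disconnection of C1–C6 and C2–C3 by an intermolecular Diels–Alder reaction.
- **Key step:** silyloxydiene A5, (E)-tert-butyldimethyl(penta-1,3-dien-2-yloxy)silane, adds to butenolide A4, 5-menthyloxy-4-methylfuran-2(5H)-one, to give the cis-fused acetal lactone A3.
- **For:** the menthyloxy acetal is a proven controller of the dienophile face. The cis ring fusion makes the future chain carbon and C7 cis by construction. Both diene substituents reinforce the regiochemistry.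
- **Against:** A4 is a β,β-disubstituted dienophile that must form a quaternary centre, and A5 does not tolerate the Lewis acids or long heating this calls for. C5 is not set at all: A3 has oxygen at C5 and the alkene at C4=C5. The isopropenyl group must then be introduced under remote control and the alkene moved to C3=C4, which is the hard 1,4-problem again. The acetal carbon needs two more carbons, and the lactone must be reduced and differentiated.
- **Comparison:** on absolute stereocontrol Alternative 2 is stronger (a stoichiometric auxiliary against a catalytic annulation of uncertain selectivity). The chosen route sets C5 in the same step as C2 and delivers the isopropenyl group fully formed, in far fewer steps after the cycloaddition.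

**Alternative 3:** Disconnection of the bond between C1 and the first chain CH2, with closure of an ε-lactone.
- **Key step:** visible-light photoredox oxidation (Ir[dF(CF3)ppy]2(dtbbpy)PF6) of caesium oxalate A7 releases two CO2 and a tertiary C1 radical. This adds 7-endo to the acrylate on the C7 oxygen to give the cis-fused lactone A6.
- **For:** radical conjugate addition is a proven way to congested quaternary centres under neutral conditions. A6 maps straight onto the target, since its methanolysis would give alcohol 18.
- **Against:** the step creates only C1. C2 and C5, with their 1,4-cis relationship, must already be present in A7, so the central stereochemical problem is moved into an unsolved precursor. The 7-endo closure needs the disfavoured s-cis ester conformer and competes with reduction of the radical and hydrogen abstraction from the allylic C2–H and C5–H. Cis fusion of a 6-7 system is likely but not enforced.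
- **Comparison:** in end-game economy Alternative 3 is stronger, and it shares with the chosen route the conformational penalty of closing a seven-membered lactone. The chosen route creates and correlates C2 and C5 in the key step and has a short enantioselective entry.

Key step: step 7

Assumption: ester aldehyde 1 is taken as a purchasable racemate, and the enantiomer of the prolinamide catalyst of step 1 is chosen to give the (S)-enone 4.

## Route

Step 1
Reactants: 1 methyl 4-methyl-5-oxopentanoate (racemic); 2 pent-1-en-3-one (ethyl vinyl ketone)
Product: 4 methyl 3-[(1S)-1,3-dimethyl-4-oxocyclohex-2-en-1-yl]propanoate, via Michael adduct methyl (4S)-4-formyl-4-methyl-7-oxononanoate 3 (not isolated)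
Conditions: N-(4-dodecylphenylsulfonyl)pyrrolidine-2-carboxamide (20 mol %, of the handedness required for (S)-4), BnNH2 (20 mol %), 4 Å MS, ClCH2CH2Cl, rt; then pyrrolidine, AcOH (20 mol % each), 40 °C
Reagents that add atoms: none
Why: Amine-catalysed asymmetric Robinson annulation: the enamine of 1 (its own stereocentre erased, so the racemate converges) adds to 2, which the sulfonamide N–H binds and directs to one enamine face, setting the quaternary centre of 3. Aldol condensation of 3 can only use the ethyl CH2 of the ketone, which gives the 2-methyl enone 4.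

Step 2
Reactants: 4 methyl 3-[(1S)-1,3-dimethyl-4-oxocyclohex-2-en-1-yl]propanoate
Product: 6 methyl 3-[(1R)-1,3-dimethyl-4-{[(trifluoromethyl)sulfonyl]oxy}cyclohexa-2,4-dien-1-yl]propanoate, via lithium cross-conjugated dienolate 5 (not isolated)
Conditions: LiN(SiMe3)2, THF, −78 °C; then PhNTf2, −78 → 0 °C
Reagents that add atoms: N-phenylbis(trifluoromethanesulfonimide), O=S(=O)(N(c1ccccc1)S(=O)(=O)C(F)(F)F)C(F)(F)F
Why: Kinetic enolisation and O-triflation; the γ-position is quaternary, so only the α'-CH2 (C5) can be deprotonated, and the ketone is far more acidic than the ester. The descriptor changes from S to R only because C6 now outranks the chain; no bond at C1 is touched.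

Step 3
Reactants: 6 methyl 3-[(1R)-1,3-dimethyl-4-{[(trifluoromethyl)sulfonyl]oxy}cyclohexa-2,4-dien-1-yl]propanoate
Product: 7 methyl 3-[(1R)-1,3-dimethylcyclohexa-2,4-dien-1-yl]propanoate
Conditions: Pd(OAc)2 (5 mol %), PPh3 (10 mol %), HCO2H, Bu3N, DMF, 60 °C
Reagents that add atoms: none
Why: Palladium-catalysed formate reduction of a vinyl triflate: zerovalent palladium inserts into C4–OTf, formate replaces triflate, and loss of CO2 with reductive elimination puts H on C4 without moving either double bond. The quaternary C1 blocks aromatisation.

Step 4
Reactants: 7 methyl 3-[(1R)-1,3-dimethylcyclohexa-2,4-dien-1-yl]propanoate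
Product: 8 3-[(1R)-1,3-dimethylcyclohexa-2,4-dien-1-yl]propanoic acid
Conditions: LiOH·H2O, THF/MeOH/H2O, rt; then cold 1 M HCl to pH 3
Reagents that add atoms: lithium hydroxide, [Li+].[OH-]
Why: Plain saponification of an unhindered methyl ester; the diene is inert to base and the brief, cold acidification avoids acid-induced isomerisation.

Step 5
Reactants: 9 3-(dimethylamino)-2-methylprop-2-enal
Product: 10 sodium (E)-2-methyl-3-oxoprop-1-en-1-olate
Conditions: NaOH (1.0 equiv), H2O, 70 °C, Me2NH removed under reduced pressure; solid dried in vacuo
Reagents that add atoms: sodium hydroxide, [Na+].[OH-]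
Why: Addition–elimination of hydroxide on the vinylogous formamide expels dimethylamine and leaves the delocalised enolate of methylmalonaldehyde as a storable salt.

Step 6
Reactants: 8 3-[(1R)-1,3-dimethylcyclohexa-2,4-dien-1-yl]propanoic acid; 10 sodium (E)-2-methyl-3-oxoprop-1-en-1-olate
Product: 12 (E)-2-methyl-3-oxoprop-1-en-1-yl 3-[(1R)-1,3-dimethylcyclohexa-2,4-dien-1-yl]propanoate, via 3-[(1R)-1,3-dimethylcyclohexa-2,4-dien-1-yl]propanoyl chloride 11 (not isolated)
Conditions: 1-chloro-N,N,2-trimethylprop-1-en-1-amine, CH2Cl2, 0 °C; then 10, 15-crown-5 (10 mol %), THF, −20 → 0 °C; rapid filtration through deactivated silica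
Reagents that add atoms: none
Why: The α-chloroenamine makes the acid chloride without releasing HCl, which protects the diene. The hard acyl chloride then acylates the ambident formyl enolate on oxygen (O-acylation of a 1,3-dicarbonyl enolate), giving the E enol ester.

Step 7
Reactants: 12 (E)-2-methyl-3-oxoprop-1-en-1-yl 3-[(1R)-1,3-dimethylcyclohexa-2,4-dien-1-yl]propanoate
Product: 13 tricyclic lactone aldehyde (bicyclo[2.2.2]oct-2-ene with bridgeheads C2 and C5, bridges C3(CH3)=C4, C1(CH3)–C6H2 and C7H(O)–C8(CH3)(CHO); ε-lactone from the C7 oxygen through C(=O)CH2CH2 to C1; formyl group over C3=C4, C7–O and C8 methyl towards the C1–C6 bridge)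
Conditions: Me2AlCl (1.5 equiv), CH2Cl2 (0.005 M), −78 → −20 °C
Reagents that add atoms: none
Why: Proposed new method: Me2AlCl binds the formyl oxygen of the β-acyloxy enal, lowers its LUMO and lets C7=C8 add across C2 and C5 of the cyclohexa-1,3-diene in a concerted, suprafacial [4+2] reaction; the closest known reaction type is the intramolecular Diels–Alder reaction of cyclohexa-1,3-dienes and cyclohexa-2,4-dienones whose dienophile hangs from the sp3 ring carbon next to the diene, here extended to an enol-ester tether and a seven-membered lactone. The new cyclohexene (C2, C3, C4, C5, C8, C7) closes by the cycloaddition itself and completes the bicyclo[2.2.2]octene, and the ε-lactone (C1, CH2, CH2, C=O, O, C7, C2) closes in the same event because C2–C7 is its last ring bond. C2 and C5 are set by C1: the four-atom tether can bring C7 to C2 only on the ring face that carries the chain, so both new bonds form cis to CH2CH2C(=O) and anti to the C1 methyl. C7 and C8 are set by the E geometry of the enol ester (O and CH3 stay cis) and by the tether, which must lie on the C1–C6 side and so places the Lewis-acid-bound formyl group endo over C3=C4; both centres are erased in step 10, so an E/Z or endo/exo mixture is tolerated. The step needs face selectivity and the regiochemistry C7 to C2 and C8 to C5; the face is fixed by the tether, and the regiochemistry is favoured by the seven- over the eight-membered ring, by the larger diene coefficient at C2 meeting the β-carbon of the enal, and by the quaternary C8 bonding to the unhindered C5. Low temperature under Lewis acid activation keeps the thermal 1,5-hydrogen shift of the diene out of play, and high dilution suppresses intermolecular addition.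

Step 8
Reactants: 13 tricyclic lactone aldehyde
Product: 14 tricyclic lactone alcohol (as 13, with C8 bearing CH3 and CH2OH)
Conditions: NaBH4, MeOH/CH2Cl2, −20 → 0 °C
Reagents that add atoms: none
Why: Chemoselective borohydride reduction of the aldehyde beside the lactone; the aldehyde has no α-hydrogen, so neither epimerisation nor elimination of the acyloxy group can occur.

Step 9
Reactants: 14 tricyclic lactone alcohol
Product: 15 tricyclic lactone mesylate (as 13, with C8 bearing CH3 and CH2OSO2CH3)
Conditions: MsCl, Et3N, CH2Cl2, 0 °C
Reagents that add atoms: methanesulfonyl chloride, CS(=O)(=O)Cl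
Why: Standard sulfonylation of a primary alcohol; the neopentyl mesylate has no β-hydrogen and resists direct displacement, so it is stable until the C7 alkoxide is unmasked.

Step 10
Reactants: 15 tricyclic lactone mesylate
Product: 18 methyl 3-[(1R,2R,5S)-2-(hydroxymethyl)-1,3-dimethyl-5-(prop-1-en-2-yl)cyclohex-3-en-1-yl]propanoate, via sodium alkoxide of the ring-opened hydroxy mesylate methyl ester 16 (not isolated), via methyl 3-[(1R,2R,5S)-2-formyl-1,3-dimethyl-5-(prop-1-en-2-yl)cyclohex-3-en-1-yl]propanoate 17 (not isolated)
Conditions: NaOMe (3 equiv), NaBH4 (2 equiv), MeOH/THF, 0 → 40 °C; AcOH quench at 0 °C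
Reagents that add atoms: sodium methoxide, C[O-].[Na+]
Why: Methoxide opens the lactone by transesterification and frees C7 alkoxide 16, in which the oxygen lone pair, the C7–C8 bond and the freely rotating C9–OMs bond can align anti-periplanar for a Grob fragmentation that gives the C2 aldehyde and the C8=C9 alkene at once. NaBH4 reduces aldehyde 17 faster than base can epimerise C2 or pull C3=C4 into conjugation. No bond at C1, C2 or C5 is broken, so the all-cis arrangement from step 7 is carried over unchanged.

Step 11
Reactants: 18 methyl 3-[(1R,2R,5S)-2-(hydroxymethyl)-1,3-dimethyl-5-(prop-1-en-2-yl)cyclohex-3-en-1-yl]propanoate; 19 umbelliferone (7-hydroxy-2H-chromen-2-one)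
Product: 20 methyl 3-[(1R,2R,5S)-1,3-dimethyl-2-{[(2-oxo-2H-chromen-7-yl)oxy]methyl}-5-(prop-1-en-2-yl)cyclohex-3-en-1-yl]propanoate
Conditions: PPh3, DIAD, THF, 0 °C → rt
Reagents that add atoms: none
Why: Mitsunobu etherification: the acidic phenol displaces the activated primary alcohol at C7 in an SN2 step that touches no stereocentre; C7 is homoallylic, so allylic transposition is not possible.

Step 12
Reactants: 20 methyl 3-[(1R,2R,5S)-1,3-dimethyl-2-{[(2-oxo-2H-chromen-7-yl)oxy]methyl}-5-(prop-1-en-2-yl)cyclohex-3-en-1-yl]propanoate
Product: 21 3-[(1R,2R,5S)-1,3-dimethyl-2-{[(2-oxo-2H-chromen-7-yl)oxy]methyl}-5-(prop-1-en-2-yl)cyclohex-3-en-1-yl]propanoic acid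
Conditions: LiOH, THF/H2O, rt; then 1 M HCl to pH 2
Reagents that add atoms: lithium hydroxide, [Li+].[OH-]
Why: Saponification of the methyl ester; any coumarin opened to the cis-hydroxycinnamate recloses on acidification, and no stereocentre is adjacent to a carbonyl.

## Compound list

1 | methyl 4-methyl-5-oxopentanoate (racemic) | COC(=O)CCC(C)C=O | starting material
2 | pent-1-en-3-one (ethyl vinyl ketone) | C=CC(=O)CC | starting material
3 | methyl (4S)-4-formyl-4-methyl-7-oxononanoate | O=C[C@](C)(CCC(=O)OC)CCC(=O)CC | intermediate (not isolated)
4 | methyl 3-[(1S)-1,3-dimethyl-4-oxocyclohex-2-en-1-yl]propanoate | CC1=C[C@](C)(CCC(=O)OC)CCC1=O | intermediate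
5 | lithium (4R)-4-(3-methoxy-3-oxopropyl)-4,6-dimethylcyclohexa-1,5-dien-1-olate | CC1=C[C@](C)(CCC(=O)OC)CC=C1[O-].[Li+] | intermediate (not isolated)
6 | methyl 3-[(1R)-1,3-dimethyl-4-{[(trifluoromethyl)sulfonyl]oxy}cyclohexa-2,4-dien-1-yl]propanoate | CC1=C[C@](C)(CCC(=O)OC)CC=C1OS(=O)(=O)C(F)(F)F | intermediate
7 | methyl 3-[(1R)-1,3-dimethylcyclohexa-2,4-dien-1-yl]propanoate | CC1=C[C@](C)(CCC(=O)OC)CC=C1 | intermediate
8 | 3-[(1R)-1,3-dimethylcyclohexa-2,4-dien-1-yl]propanoic acid | CC1=C[C@](C)(CCC(=O)O)CC=C1 | intermediate
9 | 3-(dimethylamino)-2-methylprop-2-enal | CN(C)C=C(C)C=O | starting material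
10 | sodium (E)-2-methyl-3-oxoprop-1-en-1-olate | [Na+].[O-]/C=C(\C)C=O | intermediate
11 | 3-[(1R)-1,3-dimethylcyclohexa-2,4-dien-1-yl]propanoyl chloride | CC1=C[C@](C)(CCC(=O)Cl)CC=C1 | intermediate (not isolated)
12 | (E)-2-methyl-3-oxoprop-1-en-1-yl 3-[(1R)-1,3-dimethylcyclohexa-2,4-dien-1-yl]propanoate | CC1=C[C@](C)(CCC(=O)O/C=C(\C)C=O)CC=C1 | intermediate (precursor of the key step)
13 | tricyclic lactone aldehyde: ε-lactone of 3-(7-formyl-8-hydroxy-2,6,7-trimethylbicyclo[2.2.2]oct-5-en-2-yl)propanoic acid (bicyclooctene locants; formyl syn to the alkene bridge, 8-O and 7-methyl syn to the C2–C3 bridge) | O=C[C@]1(C)[C@@H]2C=C(C)[C@@H]3[C@H]1OC(=O)CC[C@]3(C)C2 | intermediate (product of the key step)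
14 | tricyclic lactone alcohol: as 13 with CH2OH in place of CHO | OC[C@]1(C)[C@@H]2C=C(C)[C@@H]3[C@H]1OC(=O)CC[C@]3(C)C2 | intermediate
15 | tricyclic lactone mesylate: as 13 with CH2OSO2CH3 in place of CHO | CS(=O)(=O)OC[C@]1(C)[C@@H]2C=C(C)[C@@H]3[C@H]1OC(=O)CC[C@]3(C)C2 | intermediate
16 | sodium alkoxide of methyl 3-[8-hydroxy-2,6,7-trimethyl-7-{[(methylsulfonyl)oxy]methyl}bicyclo[2.2.2]oct-5-en-2-yl]propanoate (configured as in 15) | CS(=O)(=O)OC[C@]1(C)[C@@H]2C=C(C)[C@@H]([C@](C)(CCC(=O)OC)C2)[C@H]1[O-].[Na+] | intermediate (not isolated)
17 | methyl 3-[(1R,2R,5S)-2-formyl-1,3-dimethyl-5-(prop-1-en-2-yl)cyclohex-3-en-1-yl]propanoate | C=C(C)[C@@H]1C=C(C)[C@H](C=O)[C@](C)(CCC(=O)OC)C1 | intermediate (not isolated)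
18 | methyl 3-[(1R,2R,5S)-2-(hydroxymethyl)-1,3-dimethyl-5-(prop-1-en-2-yl)cyclohex-3-en-1-yl]propanoate | C=C(C)[C@@H]1C=C(C)[C@H](CO)[C@](C)(CCC(=O)OC)C1 | intermediate
19 | umbelliferone (7-hydroxy-2H-chromen-2-one) | O=c1ccc2ccc(O)cc2o1 | starting material
20 | methyl 3-[(1R,2R,5S)-1,3-dimethyl-2-{[(2-oxo-2H-chromen-7-yl)oxy]methyl}-5-(prop-1-en-2-yl)cyclohex-3-en-1-yl]propanoate | C=C(C)[C@@H]1C=C(C)[C@H](COc2ccc3ccc(=O)oc3c2)[C@](C)(CCC(=O)OC)C1 | intermediate
21 | 3-[(1R,2R,5S)-1,3-dimethyl-2-{[(2-oxo-2H-chromen-7-yl)oxy]methyl}-5-(prop-1-en-2-yl)cyclohex-3-en-1-yl]propanoic acid | C=C(C)[C@@H]1C=C(C)[C@H](COc2ccc3ccc(=O)oc3c2)[C@](C)(CCC(=O)O)C1 | target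

## Step count and risk

Total step count: 12. Longest linear sequence: 11 steps (steps 1–4 and 6–12); step 5 prepares enolate 10 in a side branch.

**Step 7 (key step, proposed new method).**
- **What may go wrong:** the cycloaddition may be too slow. The ester tether must take up the disfavoured s-cis conformation and close a seven-membered ring. Lewis-acid-induced acyl transfer from the vinylogous anhydride, intermolecular addition, or (on warming) the 1,5-hydrogen shift of the diene may then take over.
- **Fallback (known chemistry, from 7, rejoining at 14):** the dienophile is tied to C1 through a ketone, the established six-membered-ring version of this cycloaddition.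
  - MeNHOMe·HCl and iPrMgCl in THF convert 7 into the N-methoxy-N-methylamide F1.
  - The vinyllithium from purchased (E)-tert-butyl[(3-iodo-2-methylprop-2-en-1-yl)oxy]dimethylsilane and tBuLi adds to give the (E)-enone F2.
  - Intramolecular Diels–Alder reaction (Me2AlCl in CH2Cl2, or toluene at 110 °C) gives, under the same tether-imposed face control, the tricyclic ketone F3.
  - Baeyer–Villiger oxidation with Me3SiOOSiMe3 and catalytic Me3SiOTf spares the alkene; the secondary C7 migrates, giving the lactone silyl ether F4.
  - Bu4NF then gives 14.

**Step 10.**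
- **What may go wrong:** fragmentation may be slow in the protic medium, because the C7 alkoxide is hydrogen-bonded and in unfavourable equilibrium with methoxide. That allows relactonisation or internal displacement to an oxetane. If the aldehyde outlives the hydride, C2 may epimerise or the ring alkene may move into conjugation.
- **Fallback (from 15, rejoining at 18):** fragmentation as a dianion in an aprotic medium.
  - LiOH in THF/H2O at 0 °C opens the lactone to the hydroxy acid mesylate F5, whose carboxylate cannot relactonise.
  - KH (2.1 equiv) with 18-crown-6 in THF at 0 °C triggers the classical 1,3-diol monosulfonate fragmentation.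
  - A cold quench into NaBH4/EtOH gives the hydroxy acid F6.
  - Me3SiCHN2 in toluene/MeOH gives 18.

**Step 1.**
- **What may go wrong:** insufficient enantioselectivity, because CH3 and CH2CH2CO2Me differ little and the enamine geometry may be poorly controlled. The Michael addition that forms the quaternary centre may also be slow.
- **Fallback (from 1 and 2, rejoining at 4):** resolution instead of asymmetric catalysis. Pyrrolidine enamine formation, addition of 2 and AcOH/NaOAc-buffered aldol condensation give the racemic enone ester F7. Preparative chromatography on a chiral stationary phase (amylose tris(3,5-dimethylphenylcarbamate), supercritical CO2/MeOH) gives 4.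

**Step 6.**
- **What may go wrong:** competing C-acylation or double acylation of the ambident enolate, and hydrolysis or acyl transfer of the vinylogous anhydride during isolation.
- **Fallback (from 10 and 8, rejoining at 12):** reversed polarity. (COCl)2 with catalytic DMF in CH2Cl2 converts 10 into (E)-3-chloro-2-methylprop-2-enal F8. The caesium carboxylate of 8 (Cs2CO3, DMF, 0 °C) adds to F8 and expels chloride to give 12.

## Further compounds

F1 | step 7 | 3-[(1R)-1,3-dimethylcyclohexa-2,4-dien-1-yl]-N-methoxy-N-methylpropanamide | CC1=C[C@](C)(CCC(=O)N(C)OC)CC=C1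
F2 | step 7 | (E)-6-[(tert-butyldimethylsilyl)oxy]-1-[(1R)-1,3-dimethylcyclohexa-2,4-dien-1-yl]-5-methylhex-4-en-3-one | CC1=C[C@](C)(CCC(=O)/C=C(\C)CO[Si](C)(C)C(C)(C)C)CC=C1
F3 | step 7 | tricyclic ketone: as 14 with the ring oxygen absent (C7 bonded directly to the chain C=O) and C9 as its tert-butyldimethylsilyl ether | CC(C)(C)[Si](C)(C)OC[C@]1(C)[C@@H]2C=C(C)[C@@H]3[C@H]1C(=O)CC[C@]3(C)C2
F4 | step 7 | tert-butyldimethylsilyl ether of lactone alcohol 14 | CC(C)(C)[Si](C)(C)OC[C@]1(C)[C@@H]2C=C(C)[C@@H]3[C@H]1OC(=O)CC[C@]3(C)C2
F5 | step 10 | 3-[8-hydroxy-2,6,7-trimethyl-7-{[(methylsulfonyl)oxy]methyl}bicyclo[2.2.2]oct-5-en-2-yl]propanoic acid (configured as in 15) | CS(=O)(=O)OC[C@]1(C)[C@@H]2C=C(C)[C@@H]([C@](C)(CCC(=O)O)C2)[C@H]1O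
F6 | step 10 | 3-[(1R,2R,5S)-2-(hydroxymethyl)-1,3-dimethyl-5-(prop-1-en-2-yl)cyclohex-3-en-1-yl]propanoic acid | C=C(C)[C@@H]1C=C(C)[C@H](CO)[C@](C)(CCC(=O)O)C1
F7 | step 1 | racemic methyl 3-(1,3-dimethyl-4-oxocyclohex-2-en-1-yl)propanoate | CC1=CC(C)(CCC(=O)OC)CCC1=O
F8 | step 6 | (E)-3-chloro-2-methylprop-2-enal | Cl/C=C(\C)C=O
A1 | alternative 1 | 3-[2-(1,3-dioxolan-2-yl)ethyl]-2-(hydroxymethyl)-3-methyl-5-(prop-1-en-2-yl)cyclohexan-1-one (hydroxymethyl, dioxolanylethyl and isopropenyl mutually cis) | C=C(C)[C@@H]1CC(=O)[C@H](CO)[C@](C)(CCC2OCCO2)C1
A2 | alternative 1 | (5S)-3-[2-(1,3-dioxolan-2-yl)ethyl]-5-(prop-1-en-2-yl)cyclohex-2-en-1-one | C=C(C)[C@@H]1CC(=O)C=C(CCC2OCCO2)C1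
A3 | alternative 2 | cis-fused bicyclic menthyloxy acetal lactone with C5 tert-butyldimethylsilyl enol ether and C3 methyl | CC(C)[C@@H]1CC[C@@H](C)C[C@H]1O[C@@H]2OC(=O)[C@H]3[C@@H](C)C=C(O[Si](C)(C)C(C)(C)C)C[C@@]23C
A4 | alternative 2 | 5-(menthyloxy)-4-methylfuran-2(5H)-one | CC(C)[C@@H]1CC[C@@H](C)C[C@H]1O[C@@H]2OC(=O)C=C2C
A5 | alternative 2 | (E)-tert-butyldimethyl(penta-1,3-dien-2-yloxy)silane | C=C(O[Si](C)(C)C(C)(C)C)/C=C/C
A6 | alternative 3 | cis-fused ε-lactone joining the C7 oxygen to the C1 CH2CH2C(=O) chain, isopropenyl at C5 cis | C=C(C)[C@@H]1C=C(C)[C@@H]2COC(=O)CC[C@]2(C)C1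
A7 | alternative 3 | caesium oxalate half-ester of the C1 tertiary alcohol carrying the C7 acrylate (C1 configuration immaterial) | C=C(C)[C@@H]1C=C(C)[C@H](COC(=O)C=C)C(C)(OC(=O)C(=O)[O-])C1.[Cs+]
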